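I began from a ratio. At 0.417 h grey held 1.65 times the target of red, on 2.25 times the partner and the same substrate charge.

| flask | substrate | partner | remark | time |
|---|---|---|---|---|
| red | 0.30 M | 0.40 M | run made earlier |  |
| grey | 0.30 M | 0.90 M | run made earlier |  |
| blue | 0.15 M | 0.60 M | run made earlier |  |
| flask | 0.30 M | 0.600 M |  | 8.0 h |

| run | time / h | target / % |
|---|---|---|
| red | 0.133 | 10.0 |
| red | 0.417 | 22.0 |
| red | 1.00 | 11.9 |
| red | 3.00 | 3.7 |
| red | 10.0 | 3.0 |
| grey | 0.133 | 18.6 |
| grey | 0.417 | 36.3 |
| grey | 1.00 | 28.1 |
| grey | 3.00 | 3.8 |
| grey | 10.0 | 3.5 |
| blue | 0.133 | 15.6 |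
| blue | 0.417 | 15.8 |
| blue | 1.00 | 5.8 |
| blue | 3.00 | 5.3 |
| blue | 10.0 | 4.0 |

(each reading ± 0.5 percentage points)

* when, up to 8.0 h, the flask holds most target
* the amount of target, in percent of the substrate charged, at that time

The runs showed a ladder of three rungs. On the first, the rise, grey held 18.6% at 0.133 h and 36.3% at 0.417 h. On the second, the fall, it was down to 3.8% at 3.00 h. On the third, the plateau, it held 3.5% at 10.0 h, a step of 0.3 percentage points against a scatter of 0.5 points. So the reading worth taking lay on the first rung. Red and grey each stood highest at 0.417 h among their readings, so I reckoned there.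

I worked with the fraction left, f, the part of the substrate charged not held as target. I assumed ln f falls in a straight line with the partner charge. ln(1/f) was 0.248 in red and 0.451 in grey. From these, 0.405 /M was the loss slope b, the fall in ln f per unit of partner charge at this substrate charge and reading time. Red's f, multiplied by exp(−b) per unit of added partner, gave the flask 71.9% left, so I expected 28.1% target at that reading.

The forecast, which gave a peak and not a reading, put 30% at 0.47 h, since the flask “sits between them”. The flask gave 31.2% at 0.520 h, of which 24.8% was crystals. My 28.1% stood for 0.417 h, an earlier time than that, so it is not the same quantity as this peak.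

    partner → second intermediate (k = 0.0350 /min)
    substrate → open intermediate (k = 0.0570 /min)
    target ⇌ isomer of the product (K = 21.0, k = 0.210 /min)
    second intermediate → decomposed reagent (k = 0.0440 /min)
    open intermediate + second intermediate → target (k = 22.0 /M/min)
    2 open intermediate → homo product (k = 18.0 /M/min)
    crystals ⇌ target, rate k7*(cs7 - [target]) while solid is left; crystals form when [target] > cs7 (solubility = 19.0 mM, k = 1.20 /min)

I carried b to the neighbour with 1.0 M of partner, more than grey's charge. Red's f and b gave it 61.2% left, so I reckoned 38.8% target at the reading time. Its peak was 37.7%, which is 1.1 points less than that reckoning, so here the straight line overshot. At 8.00 h it held 4.24% target and 89.0% isomer of the product.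

The earlier runs and the new flask come from a simulation on assumed constants; scatter was added.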